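**Plan**

Ring A is the methoxy-bearing benzo ring, ring B the quinone ring (C1–C4) and ring C the dimethoxyphenyl ring (C1′–C6′) on C8.
- Retrosynthetic cuts, in order: the C2 O–CH3 bond; the C2–O and C4=O bonds of ring B, back to a 1-tetralone; C1′–C2′ and C5′–C6′ of ring C, after returning two hydrogens; the C8–C(sp) bond, back to a peri triflate; and the C1–C8a acyl bond.
- Enabling feature: ring C is joined through C1′ to C8, across the peri gap from the C1 carbonyl, and its only substituents are vicinal methoxy groups on C3′ and C4′. A C8 ethynyl group can therefore supply C1′ and C6′, and 2,3-dimethoxybutadiene can supply C2′–C5′ with both oxygens already in place.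
- Forward order: ring B closes first by Friedel–Crafts acylation onto ring A, and the peri oxygen is exchanged for an ethynyl group. Ring C is then built by cobalt-catalysed [4+2] cycloaddition and dehydrogenated. Ring B is oxidised last to the hydroxyquinone and O-methylated.
- Stereochemistry: the target has no stereocentre, so none is set.

Key step: step 6

Assumption: the arylbutanoic acid that opens the route and the two small reagents that bring in the alkyne carbons and the diene carbons are taken as catalogue compounds.

**Route**

Step 1
Reactants: 1 4-(3,5-dimethoxyphenyl)butanoic acid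
Product: 2 6,8-dimethoxy-3,4-dihydronaphthalen-1(2H)-one
Conditions: PPA (as solvent), 85 °C
Reagents that add atoms: none
Why: Intramolecular Friedel–Crafts acylation, in which the acylium ion attacks one of the two equivalent ring positions ortho to the side chain, each activated by both methoxy groups and the only ones that close a six-membered ring.

Step 2
Reactants: 2 6,8-dimethoxy-3,4-dihydronaphthalen-1(2H)-one
Product: 4 8-hydroxy-6-methoxy-3,4-dihydronaphthalen-1(2H)-one, via dichloroboryl aryl ether 3 (not isolated)
Conditions: BCl3 (1.3 equiv), CH2Cl2, −78 to 0 °C; then H2O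
Reagents that add atoms: none
Why: Chelation-directed Lewis-acid ether cleavage, in which BCl3 bridges the C1 carbonyl and the peri methoxy oxygen so that chloride removes only that methyl group, while the unchelated 6-methoxy group should survive at 0 °C.

Step 3
Reactants: 4 8-hydroxy-6-methoxy-3,4-dihydronaphthalen-1(2H)-one
Product: 5 3-methoxy-8-oxo-5,6,7,8-tetrahydronaphthalen-1-yl trifluoromethanesulfonate
Conditions: Tf2O (1.2 equiv), pyridine, CH2Cl2, 0 °C to rt
Reagents that add atoms: trifluoromethanesulfonic anhydride, O=S(=O)(OS(=O)(=O)C(F)(F)F)C(F)(F)F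
Why: O-Sulfonylation of a phenol (triflation), in which pyridine breaks the hydrogen bond to the ketone and is too weak a base to form an enol triflate from the tetralone.

Step 4
Reactants: 5 3-methoxy-8-oxo-5,6,7,8-tetrahydronaphthalen-1-yl trifluoromethanesulfonate; 6 ethynyltrimethylsilane
Product: 7 6-methoxy-8-[(trimethylsilyl)ethynyl]-3,4-dihydronaphthalen-1(2H)-one
Conditions: PdCl2(PPh3)2 (5 mol %), CuI (10 mol %), Et3N, DMF, 70 °C
Reagents that add atoms: ethynyltrimethylsilane, C[Si](C)(C)C#C
Why: Sonogashira coupling, in which the ortho ketone speeds oxidative addition of the C–OTf bond to zerovalent palladium, the acetylide formed from 6 with CuI and Et3N transmetalates, and the silyl cap prevents a second coupling.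

Step 5
Reactants: 7 6-methoxy-8-[(trimethylsilyl)ethynyl]-3,4-dihydronaphthalen-1(2H)-one
Product: 8 8-ethynyl-6-methoxy-3,4-dihydronaphthalen-1(2H)-one
Conditions: K2CO3 (0.2 equiv), MeOH–THF, 0 °C
Reagents that add atoms: none
Why: Base-catalysed protodesilylation of an alkynylsilane by methoxide attack at silicon, kept cold and short so that methanol does not add to the alkyne next to the ketone.

Step 6
Reactants: 8 8-ethynyl-6-methoxy-3,4-dihydronaphthalen-1(2H)-one; 9 2,3-dimethoxybuta-1,3-diene
Product: 10 8-(4,5-dimethoxycyclohexa-1,4-dien-1-yl)-6-methoxy-3,4-dihydronaphthalen-1(2H)-one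
Conditions: CoBr2(dppe) (10 mol %), Zn dust (20 mol %), ZnI2 (20 mol %), 9 (3 equiv), CH2Cl2, rt; filtration through Et3N-washed silica
Reagents that add atoms: 2,3-dimethoxybuta-1,3-diene, C=C(OC)C(=C)OC
Why: Zn reduces CoBr2(dppe) to monovalent cobalt and ZnI2 abstracts halide to open coordination sites; the metal then binds the terminal alkyne of 8 and the s-cis diene 9, joins them oxidatively to a cobaltacycle with one new C–C bond and forms the other by reductive elimination, releasing the 1,4-diene and the catalyst. The closest known reaction type is the cobalt-catalysed neutral Diels–Alder reaction of unactivated terminal arylalkynes with 2,3-disubstituted butadienes, oxygen-substituted ones included. Ring C closes as a six-membered carbocycle by an intermolecular metal-templated [4+2] cycloaddition that forms C1′–C2′ and C5′–C6′, the alkyne giving two carbons and the diene four. No stereocentre arises, because both new sp3 carbons are CH2 groups. The step needs chemoselectivity for the cross-cycloaddition over alkyne cyclotrimerisation but no regiocontrol, since 9 is symmetrical; the excess of diene and the bidentate dppe ligand, which leaves room for one alkyne beside the diene, should secure it. The aryl ketone and methyl ethers are spectators, and the base-buffered filtration protects the acid-labile bis(enol ether).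

Step 7
Reactants: 10 8-(4,5-dimethoxycyclohexa-1,4-dien-1-yl)-6-methoxy-3,4-dihydronaphthalen-1(2H)-one
Product: 11 8-(3,4-dimethoxyphenyl)-6-methoxy-3,4-dihydronaphthalen-1(2H)-one
Conditions: DDQ (1.1 equiv), toluene, rt
Reagents that add atoms: none
Why: Dehydrogenative aromatisation by DDQ, in which hydride is taken from a doubly allylic CH2 group next to an enol ether and proton loss gives the arene, far faster at room temperature than any attack on the tetralone CH2 groups.

Step 8
Reactants: 11 8-(3,4-dimethoxyphenyl)-6-methoxy-3,4-dihydronaphthalen-1(2H)-one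
Product: 13 8-(3,4-dimethoxyphenyl)-2-hydroxy-6-methoxynaphthalene-1,4-dione, via potassium quinone-2-olate 12 (not isolated)
Conditions: KOtBu (4 equiv), O2 (1 atm), tBuOH, 25 °C; then aq. HCl
Reagents that add atoms: dioxygen, O=O
Why: Base-mediated autoxidation of a 1-tetralone to a 2-hydroxy-1,4-naphthoquinone, in which the C2 enolate takes up oxygen, further enolisation and oxygenation carry C2–C4 to the quinone level, and the acidic product is held as its potassium salt, which resists further oxidation.

Step 9
Reactants: 13 8-(3,4-dimethoxyphenyl)-2-hydroxy-6-methoxynaphthalene-1,4-dione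
Product: 14 8-(3,4-dimethoxyphenyl)-2,6-dimethoxynaphthalene-1,4-dione (CNP0128574.0)
Conditions: MeOH, conc. HCl (cat.), reflux
Reagents that add atoms: methanol, CO
Why: Acid-catalysed Fischer-type etherification of a vinylogous carboxylic acid, for which the 2-methoxy-1,4-quinone is the thermodynamic product, so that any 4-methoxy-1,2-quinone isomer should equilibrate to it in acidic methanol.

**Compound list**

1 | 4-(3,5-dimethoxyphenyl)butanoic acid | COc1cc(CCCC(=O)O)cc(OC)c1 | starting material
2 | 6,8-dimethoxy-3,4-dihydronaphthalen-1(2H)-one | COc1cc(OC)c2C(=O)CCCc2c1 | intermediate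
3 | dichloro[(3-methoxy-8-oxo-5,6,7,8-tetrahydronaphthalen-1-yl)oxy]borane | COc1cc(OB(Cl)Cl)c2C(=O)CCCc2c1 | intermediate (not isolated)
4 | 8-hydroxy-6-methoxy-3,4-dihydronaphthalen-1(2H)-one | COc1cc(O)c2C(=O)CCCc2c1 | intermediate
5 | 3-methoxy-8-oxo-5,6,7,8-tetrahydronaphthalen-1-yl trifluoromethanesulfonate | COc1cc(OS(=O)(=O)C(F)(F)F)c2C(=O)CCCc2c1 | intermediate
6 | ethynyltrimethylsilane | C[Si](C)(C)C#C | starting material
7 | 6-methoxy-8-[(trimethylsilyl)ethynyl]-3,4-dihydronaphthalen-1(2H)-one | COc1cc(C#C[Si](C)(C)C)c2C(=O)CCCc2c1 | intermediate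
8 | 8-ethynyl-6-methoxy-3,4-dihydronaphthalen-1(2H)-one | COc1cc(C#C)c2C(=O)CCCc2c1 | intermediate
9 | 2,3-dimethoxybuta-1,3-diene | C=C(OC)C(=C)OC | starting material
10 | 8-(4,5-dimethoxycyclohexa-1,4-dien-1-yl)-6-methoxy-3,4-dihydronaphthalen-1(2H)-one | COC1=C(OC)CC(c2cc(OC)cc3CCCC(=O)c23)=CC1 | intermediate
11 | 8-(3,4-dimethoxyphenyl)-6-methoxy-3,4-dihydronaphthalen-1(2H)-one | COc1cc(-c2ccc(OC)c(OC)c2)c2C(=O)CCCc2c1 | intermediate
12 | potassium 8-(3,4-dimethoxyphenyl)-6-methoxy-1,4-dioxo-1,4-dihydronaphthalen-2-olate | [K+].[O-]C1=CC(=O)c2cc(OC)cc(-c3ccc(OC)c(OC)c3)c2C1=O | intermediate (not isolated)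
13 | 8-(3,4-dimethoxyphenyl)-2-hydroxy-6-methoxynaphthalene-1,4-dione | OC1=CC(=O)c2cc(OC)cc(-c3ccc(OC)c(OC)c3)c2C1=O | intermediate
14 | 8-(3,4-dimethoxyphenyl)-2,6-dimethoxynaphthalene-1,4-dione | COC1=CC(=O)c2cc(OC)cc(-c3ccc(OC)c(OC)c3)c2C1=O | target

**Count**

Total steps: 9. Longest linear sequence: 9 steps (1 to 14).

**Steps most likely to fail**

Step 6. The cycloaddition may be lost to cyclotrimerisation of the alkyne, to sequestration of the cobalt between the peri carbonyl and the alkyne, or to ZnI2-promoted breakdown of the enol ethers. The fallback brings ring C in intact. It sets out from triflate 5: a Suzuki–Miyaura coupling with (3,4-dimethoxyphenyl)boronic acid (Pd(OAc)2, SPhos, K3PO4, toluene–H2O, 90 °C) should give the biaryl ketone directly. It comes back to the route at 11, so steps 4 to 7 are skipped, at the price of a coupling at the hindered peri position. No compound outside the list is formed (F0).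

Step 8. The autoxidation may run on to oxidative cleavage of ring B, or the enolate may self-condense before it is oxygenated. The fallback oxidises ring B in stages and sets out from 11:
- SeO2 in AcOH at 100 °C (Riley oxidation with dehydrogenation) should give 8-(3,4-dimethoxyphenyl)-6-methoxynaphthalene-1,2-dione F1.
- Thiele–Winter acetoxylation (Ac2O, BF3·OEt2, rt) adds the C4 oxygen and should give 8-(3,4-dimethoxyphenyl)-6-methoxynaphthalene-1,2,4-triyl triacetate F2.
- NaOMe in MeOH releases 8-(3,4-dimethoxyphenyl)-6-methoxynaphthalene-1,2,4-triol F3, which air oxidises in the same flask; acidification then returns the route to 13.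

Step 4. Oxidative addition into the chelating, hindered triflate may be slow, so that amine-induced S–O cleavage back to the phenol and copper-mediated dimerisation of the alkyne take over. The fallback sets out from 5 and uses a Stille coupling with tributyl(ethynyl)stannane (Pd(PPh3)4, LiCl, dioxane, 90 °C). It needs neither CuI nor amine and delivers the terminal alkyne directly, so it comes back to the route at 8 and step 5 is skipped. No compound outside the list is formed (F0).

**Further compounds**

F0 | step 6 | none | none
F1 | step 8 | 8-(3,4-dimethoxyphenyl)-6-methoxynaphthalene-1,2-dione | O=C1C(=O)C=Cc2cc(OC)cc(-c3ccc(OC)c(OC)c3)c21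
F2 | step 8 | 8-(3,4-dimethoxyphenyl)-6-methoxynaphthalene-1,2,4-triyl triacetate | CC(=O)Oc1cc(OC(C)=O)c2cc(OC)cc(-c3ccc(OC)c(OC)c3)c2c1OC(C)=O
F3 | step 8 | 8-(3,4-dimethoxyphenyl)-6-methoxynaphthalene-1,2,4-triol | Oc1cc(O)c2cc(OC)cc(-c3ccc(OC)c(OC)c3)c2c1O
F0 | step 4 | none | none
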